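**Retrosynthetic overview**
1. The route rests on C4 of the chroman-2-one: a doubly benzylic methine between ring A (C4a) and the 4-hydroxyphenyl ring, whose third carbon neighbour, the C3 methylene, carries only the lactone carbonyl C2.
2. Key disconnection: C2–C3 and C4–C1′ are made together by a copper-catalysed three-component radical relay on ring A styrene 2 with BrCCl3 and arylboronic acid 3; the styrene comes from the aldehyde by Wittig methylenation.
3. C2 travels as CCl3 and is unmasked without strong acid (CCl3 → CH=CCl2 → C≡CH → CH2CO2Me), because direct hydrolysis of an alkyl CCl3 group needs hot concentrated mineral acid, which would cleave the trimethoxyaryl–C4 bond.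
4. The C8 acyl group is put on the still symmetric ring A by Friedel–Crafts acylation; the new ketone then singles out, by chelation, the flanking methoxy oxygen that becomes O1.
5. Ring order: the three benzene rings are bought; the lactone ring (O1–C2 bond) is the only ring formed, in step 7, before the final demethylation.

Key step: step 2

Assumption: the sense of induction of the copper–bisoxazoline catalyst on this di-ortho-substituted styrene cannot be predicted, so the (S,S)-ligand is written and its antipode is to be used if it delivers the (R)-enantiomer of 5.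

**Step 1**
Reactants: 1 2,4,6-trimethoxybenzaldehyde
Product: 2 1,3,5-trimethoxy-2-vinylbenzene
Conditions: Ph3PCH3Br (1.3 equiv), KOtBu (1.25 equiv), THF, 0 °C → rt; Et3N-deactivated silica
Reagents that add atoms: methyltriphenylphosphonium bromide, C[P+](c1ccccc1)(c1ccccc1)c1ccccc1.[Br-]
Why: Wittig methylenation of a non-enolisable aryl aldehyde with methylenetriphenylphosphorane is dependable even with two ortho methoxy groups; no stereocentre is formed and the acid-sensitive styrene is kept away from acid.

**Step 2**
Reactants: 2 1,3,5-trimethoxy-2-vinylbenzene; 3 [4-(benzyloxy)phenyl]boronic acid; 4 bromotrichloromethane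
Product: 5 (S)-2-{1-[4-(benzyloxy)phenyl]-3,3,3-trichloropropyl}-1,3,5-trimethoxybenzene
Conditions: Cu(CH3CN)4PF6 (10 mol%), 2,2′-(propane-2,2-diyl)bis[(4S)-4-phenyl-4,5-dihydrooxazole] (12 mol%), 3 (2 equiv), K3PO4 (2 equiv), H2O (2 equiv), 4 (1.5 equiv, added over 6 h), CH2Cl2/DMAc 4:1, −10 °C, Ar, dark
Reagents that add atoms: none
Why: Proposed new method: monovalent copper bound to the bisoxazoline abstracts bromine from BrCCl3, the electrophilic trichloromethyl radical adds to the unsubstituted terminus of the electron-rich styrene (C2–C3 bond), and the benzylic C4 radical is captured by the aryl complex of divalent copper formed by phosphate-assisted transmetalation of 3, after which the trivalent copper intermediate reductively eliminates the C4–aryl bond and returns monovalent copper. The closest known reaction types are the copper–bisoxazoline enantioselective trifluoromethyl-arylation of styrenes with arylboronic acids and the copper-mediated atom-transfer (Kharasch) addition of BrCCl3 to styrenes. No ring is closed. The single new stereocentre C4 is set in the radical capture and reductive elimination at copper, where the ligand has to tell the di-ortho-methoxylated ring A from the slim CH2CCl3 arm, and the (S)-configuration is required. The step needs regioselective radical addition, secured by the free CH2 terminus and the stabilised benzylic radical, and it needs capture at copper to outrun bromine-atom transfer and oxidation of the very electron-rich radical to a cation, which is why BrCCl3 is kept at low concentration, the temperature is low and the medium is buffered by K3PO4. The CCl3 group is chosen because it cannot lactonise onto ring A or acidify C4 during the coupling.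

**Step 3**
Reactants: 5 (S)-2-{1-[4-(benzyloxy)phenyl]-3,3,3-trichloropropyl}-1,3,5-trimethoxybenzene
Product: 6 (S)-2-{1-[4-(benzyloxy)phenyl]-3,3-dichloroprop-2-en-1-yl}-1,3,5-trimethoxybenzene
Conditions: KOtBu (1.2 equiv), THF, −20 → 0 °C; aq NH4Cl
Reagents that add atoms: none
Why: Base-induced E2 dehydrochlorination of a 2,2,2-trichloroethyl group to a 1,1-dichlorovinyl group is standard because the methylene hydrogens next to CCl3 are the most acidic in the molecule, whereas the hindered, electron-rich diarylmethine C4–H should not be removed by the alkoxide at or below 0 °C, so C4 is expected to keep its configuration.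

**Step 4**
Reactants: 6 (S)-2-{1-[4-(benzyloxy)phenyl]-3,3-dichloroprop-2-en-1-yl}-1,3,5-trimethoxybenzene
Product: 9 (S)-2-{1-[4-(benzyloxy)phenyl]prop-2-yn-1-yl}-1,3,5-trimethoxybenzene, via chloroalkyne 7 (not isolated), via lithium acetylide 8 (not isolated)
Conditions: n-BuLi (2.2 equiv), THF, −78 °C, 1 h; sat. aq NH4Cl, −78 °C → rt
Reagents that add atoms: none
Why: This is the 1,1-dichloroalkene variant of the second stage of the Corey–Fuchs alkyne synthesis: vinylic deprotonation and loss of LiCl give chloroalkyne 7, chlorine–lithium exchange with the second equivalent gives acetylide 8, whose negative charge disfavours removal of the propargylic C4–H, and cold protonation releases alkyne 9 with C4 unchanged.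

**Step 5**
Reactants: 9 (S)-2-{1-[4-(benzyloxy)phenyl]prop-2-yn-1-yl}-1,3,5-trimethoxybenzene
Product: 10 methyl (S)-3-[4-(benzyloxy)phenyl]-3-(2,4,6-trimethoxyphenyl)propanoate
Conditions: [Rh(cod)Cl]2 (2.5 mol%), P(4-FC6H4)3 (10 mol%), 4-methylpyridine N-oxide (1.2 equiv), MeOH (5 equiv), MeCN, 60 °C
Reagents that add atoms: 4-methylpyridine N-oxide, Cc1cc[n+]([O-])cc1; methanol, CO
Why: Rhodium-catalysed oxygenative addition to a terminal alkyne: the alkyne rearranges at monovalent rhodium to a vinylidene, oxygen-atom transfer from the N-oxide gives a metal-bound ketene and methanol adds to it, so the terminal carbon becomes the ester carbon C2 under neutral conditions that cannot epimerise C4.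

**Step 6**
Reactants: 10 methyl (S)-3-[4-(benzyloxy)phenyl]-3-(2,4,6-trimethoxyphenyl)propanoate; 11 3-phenylpropanoyl chloride
Product: 12 methyl (S)-3-[4-(benzyloxy)phenyl]-3-[2,4,6-trimethoxy-3-(3-phenylpropanoyl)phenyl]propanoate
Conditions: 11 (1.2 equiv), SnCl4 (1.2 equiv), CH2Cl2, −40 → 0 °C; aq NaHCO3
Reagents that add atoms: none
Why: Friedel–Crafts acylation should occur at one of the two equivalent free positions of ring A, each ortho to two methoxy groups and para to the third and far more nucleophilic than the benzyloxyphenyl ring, and the deactivating ketone stops a second acylation while marking the neighbouring methoxy oxygen that is to become O1.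

**Step 7**
Reactants: 12 methyl (S)-3-[4-(benzyloxy)phenyl]-3-[2,4,6-trimethoxy-3-(3-phenylpropanoyl)phenyl]propanoate
Product: 14 (S)-4-(4-hydroxyphenyl)-5,7-dimethoxy-8-(3-phenylpropanoyl)chroman-2-one, via hydroxy ester 13 (not isolated)
Conditions: BCl3 (5 equiv), C6HMe5 (3 equiv), CH2Cl2, −78 → 0 °C; H2O; then TsOH·H2O (10 mol%), PhMe, 80 °C
Reagents that add atoms: none
Why: BCl3 cleaves the aryl benzyl ether (cation trapped by pentamethylbenzene) and, by chelation to the ketone, the methoxy group that is both ortho to the ketone and flanked by two substituents, while the methoxy group para to the ketone (future C5) is left, so the acid-catalysed lactonisation of the freed phenol onto the ester (6-exo-trig acyl substitution, helped by buttressing from the C5 methoxy group) can only give the 8-acyl chroman-2-one; any material that also loses the C7 methyl group converges in step 8.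

**Step 8**
Reactants: 14 (S)-4-(4-hydroxyphenyl)-5,7-dimethoxy-8-(3-phenylpropanoyl)chroman-2-one
Product: 15 (S)-5,7-dihydroxy-4-(4-hydroxyphenyl)-8-(3-phenylpropanoyl)chroman-2-one
Conditions: BBr3 (6 equiv), CH2Cl2, −78 → 0 °C; ice-water
Reagents that add atoms: none
Why: BBr3 demethylation cleaves both aryl methyl ethers (the C7 ether assisted by chelation to the ketone) whereas the aryl ester of the lactone has no alkyl–oxygen bond to cleave, and a cold, brief aqueous work-up is meant to avoid ring opening and reclosure onto the C5 oxygen; C4 is not touched.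

**Compound list**
1 | 2,4,6-trimethoxybenzaldehyde | COc1cc(OC)c(C=O)c(OC)c1 | starting material
2 | 1,3,5-trimethoxy-2-vinylbenzene | C=Cc1c(OC)cc(OC)cc1OC | intermediate
3 | [4-(benzyloxy)phenyl]boronic acid | OB(O)c1ccc(OCc2ccccc2)cc1 | starting material
4 | bromotrichloromethane | ClC(Cl)(Cl)Br | starting material
5 | (S)-2-{1-[4-(benzyloxy)phenyl]-3,3,3-trichloropropyl}-1,3,5-trimethoxybenzene | ClC(Cl)(Cl)C[C@@H](c1ccc(OCc2ccccc2)cc1)c1c(OC)cc(OC)cc1OC | intermediate
6 | (S)-2-{1-[4-(benzyloxy)phenyl]-3,3-dichloroprop-2-en-1-yl}-1,3,5-trimethoxybenzene | ClC(Cl)=C[C@@H](c1ccc(OCc2ccccc2)cc1)c1c(OC)cc(OC)cc1OC | intermediate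
7 | (S)-2-{1-[4-(benzyloxy)phenyl]-3-chloroprop-2-yn-1-yl}-1,3,5-trimethoxybenzene (chloroalkyne, formed in the flask) | ClC#C[C@@H](c1ccc(OCc2ccccc2)cc1)c1c(OC)cc(OC)cc1OC | intermediate
8 | lithium acetylide of 9, lithium (R)-3-[4-(benzyloxy)phenyl]-3-(2,4,6-trimethoxyphenyl)prop-1-yn-1-ide (same spatial arrangement as 9; the descriptor changes only because lithium outranks hydrogen; formed in the flask) | [Li]C#C[C@@H](c1ccc(OCc2ccccc2)cc1)c1c(OC)cc(OC)cc1OC | intermediate
9 | (S)-2-{1-[4-(benzyloxy)phenyl]prop-2-yn-1-yl}-1,3,5-trimethoxybenzene | C#C[C@@H](c1ccc(OCc2ccccc2)cc1)c1c(OC)cc(OC)cc1OC | intermediate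
10 | methyl (S)-3-[4-(benzyloxy)phenyl]-3-(2,4,6-trimethoxyphenyl)propanoate | COC(=O)C[C@@H](c1ccc(OCc2ccccc2)cc1)c1c(OC)cc(OC)cc1OC | intermediate
11 | 3-phenylpropanoyl chloride | O=C(Cl)CCc1ccccc1 | starting material
12 | methyl (S)-3-[4-(benzyloxy)phenyl]-3-[2,4,6-trimethoxy-3-(3-phenylpropanoyl)phenyl]propanoate | COC(=O)C[C@@H](c1ccc(OCc2ccccc2)cc1)c1c(OC)cc(OC)c(C(=O)CCc2ccccc2)c1OC | intermediate
13 | methyl (S)-3-[2-hydroxy-4,6-dimethoxy-3-(3-phenylpropanoyl)phenyl]-3-(4-hydroxyphenyl)propanoate (formed in the flask) | COC(=O)C[C@@H](c1ccc(O)cc1)c1c(OC)cc(OC)c(C(=O)CCc2ccccc2)c1O | intermediate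
14 | (S)-4-(4-hydroxyphenyl)-5,7-dimethoxy-8-(3-phenylpropanoyl)chroman-2-one | O=C1C[C@@H](c2ccc(O)cc2)c2c(OC)cc(OC)c(C(=O)CCc3ccccc3)c2O1 | intermediate
15 | (S)-5,7-dihydroxy-4-(4-hydroxyphenyl)-8-(3-phenylpropanoyl)chroman-2-one | O=C1C[C@@H](c2ccc(O)cc2)c2c(O)cc(O)c(C(=O)CCc3ccccc3)c2O1 | target

**Step count**
Total: 8 steps. Longest linear sequence: 8 steps (1 → 15).

**Steps most likely to fail**

Step 2 (proposed new method). Bromine-atom transfer to the benzylic radical, or its oxidation to a cation, may outrun capture by the arylcopper species and give racemic or non-arylated material. Transmetalation of the boronic acid may be slow, and facial discrimination at the hindered di-ortho-substituted radical may be poor. Fallback by known chemistry, setting out from 1 and returning at 10: Horner–Wadsworth–Emmons olefination of aldehyde 1 (trimethyl phosphonoacetate, NaH, THF) gives methyl (E)-3-(2,4,6-trimethoxyphenyl)prop-2-enoate F1. Rhodium-catalysed asymmetric conjugate addition of boronic acid 3 (Hayashi–Miyaura reaction; [RhCl(C2H4)2]2, chiral diene or BINAP of the hand that gives the (S)-ester, KOH, dioxane/H2O, 60 °C) then gives ester 10 directly. Steps 2 to 5 fall away.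

Step 5. Formation of the rhodium vinylidene may be slow at the hindered propargylic diarylmethine, so that alkyne oligomerisation or low conversion takes over. Fallback from 9, returning at 10: hydroboration with dicyclohexylborane (THF, 0 °C) gives {(1E,3S)-3-[4-(benzyloxy)phenyl]-3-(2,4,6-trimethoxyphenyl)prop-1-en-1-yl}dicyclohexylborane F2. It is oxidised in the same flask with NaBO3·4H2O to (S)-3-[4-(benzyloxy)phenyl]-3-(2,4,6-trimethoxyphenyl)propanal F3. Pinnick oxidation (NaClO2, NaH2PO4, 2-methyl-2-butene in large excess to keep hypochlorite off ring A, t-BuOH/H2O) gives (S)-3-[4-(benzyloxy)phenyl]-3-(2,4,6-trimethoxyphenyl)propanoic acid F4. Methylation with trimethylsilyldiazomethane (MeOH/PhMe) returns ester 10.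

Step 6. The acylium ion may attack ring A at the carbon bearing C4 with loss of the side chain, the acid may reversibly cleave the ring A–C4 bond and erode the configuration, and the benzyl ether may be partly lost. Fallback from 10, returning at 12: Vilsmeier–Haack formylation (POCl3, DMF, 0 °C → rt), a weaker and bulkier electrophile without strong protic acid, gives {3-[(S)-1-[4-(benzyloxy)phenyl]-3-methoxy-3-oxopropyl]-2,4,6-trimethoxybenzylidene}dimethylammonium chloride F5. Work-up with aq NaOAc hydrolyses it to methyl (S)-3-[4-(benzyloxy)phenyl]-3-(3-formyl-2,4,6-trimethoxyphenyl)propanoate F6. PhCH2CH2MgBr (THF, −78 °C) adds to the aldehyde in preference to the methyl ester and gives methyl (3S)-3-[4-(benzyloxy)phenyl]-3-[3-(1-hydroxy-3-phenylpropyl)-2,4,6-trimethoxyphenyl]propanoate F7, as both epimers at the carbinol carbon. Dess–Martin periodinane buffered with NaHCO3 (CH2Cl2) oxidises both epimers to ketone 12.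

**Further compounds**
F1 | step 2 | methyl (E)-3-(2,4,6-trimethoxyphenyl)prop-2-enoate | COC(=O)/C=C/c1c(OC)cc(OC)cc1OC
F2 | step 5 | {(1E,3S)-3-[4-(benzyloxy)phenyl]-3-(2,4,6-trimethoxyphenyl)prop-1-en-1-yl}dicyclohexylborane | C1CCCCC1B(/C=C/[C@@H](c1ccc(OCc2ccccc2)cc1)c1c(OC)cc(OC)cc1OC)C1CCCCC1
F3 | step 5 | (S)-3-[4-(benzyloxy)phenyl]-3-(2,4,6-trimethoxyphenyl)propanal | O=CC[C@@H](c1ccc(OCc2ccccc2)cc1)c1c(OC)cc(OC)cc1OC
F4 | step 5 | (S)-3-[4-(benzyloxy)phenyl]-3-(2,4,6-trimethoxyphenyl)propanoic acid | OC(=O)C[C@@H](c1ccc(OCc2ccccc2)cc1)c1c(OC)cc(OC)cc1OC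
F5 | step 6 | {3-[(S)-1-[4-(benzyloxy)phenyl]-3-methoxy-3-oxopropyl]-2,4,6-trimethoxybenzylidene}dimethylammonium chloride | COC(=O)C[C@@H](c1ccc(OCc2ccccc2)cc1)c1c(OC)cc(OC)c(C=[N+](C)C)c1OC.[Cl-]
F6 | step 6 | methyl (S)-3-[4-(benzyloxy)phenyl]-3-(3-formyl-2,4,6-trimethoxyphenyl)propanoate | COC(=O)C[C@@H](c1ccc(OCc2ccccc2)cc1)c1c(OC)cc(OC)c(C=O)c1OC
F7 | step 6 | methyl (3S)-3-[4-(benzyloxy)phenyl]-3-[3-(1-hydroxy-3-phenylpropyl)-2,4,6-trimethoxyphenyl]propanoate | COC(=O)C[C@@H](c1ccc(OCc2ccccc2)cc1)c1c(OC)cc(OC)c(C(O)CCc2ccccc2)c1OC
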